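**Strategy.** Ring B (labdane numbering) is disconnected at C5–C6 and C8–C9 into a ring A enolate carrying the C10 quaternary centre and the four-carbon ynal C6–C7–C8–C17. One flask joins them: an aldol addition forges C5–C6 and makes C6 the carbinol, then a palladium Alder-ene cycloisomerisation of the resulting 1,7-enyne forges C8–C9, creating the C8=C17 methylene and a C9 vinyl handle. The step exploits the β-hydroxy ketone pattern C4(=O)–C5–C6(OH) latent in rings A and B and the methylene carbon C8 flanking C9. Only C10 is set by catalysis; C5, C6 and C9 are relayed from it. A hydroxyl-directed hydroformylation later builds the C4 quaternary centre.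

Key step: step 3

Remark: the target is treated as the open 6-hydroxy-18-aldehyde drawn (a 6,18-lactol tautomer would be the same compound); locants are labdane-type (decalin C1–C10, C17 methylene carbon, C18 formyl carbon, C19 methyl on C4, side chain C11–C16 up to the butenolide ring carbon).

Step 1
Reactants: 1 3-methylcyclohex-2-en-1-one; 2 propyne
Product: 5 (R)-trimethyl{[3-methyl-3-((E)-prop-1-en-1-yl)cyclohex-1-en-1-yl]oxy}silane, via (E)-propenylalane 3 (not isolated), via aluminium enolate 4 (not isolated)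
Conditions: i-Bu2AlH, hexane, 50 °C (sealed); 1, copper thiophene-2-carboxylate (10 mol %), chiral aminophosphine Ph2PN[CH(CH3)Ph]2 (11 mol %, antipode that gives R), Et2O, −30 °C; TMSOTf, −30 to 0 °C
Reagents that add atoms: trimethylsilyl trifluoromethanesulfonate, C[Si](C)(C)OS(=O)(=O)C(F)(F)F
Why: Hydroalumination of the terminal alkyne gives the (E)-alkenylalane, whose copper-catalysed asymmetric conjugate addition to the β-methyl enone sets the quaternary C10 centre under ligand control, and O-silylation of the aluminium enolate fixes the C4–C5 enol ether regiochemistry.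

Step 2
Reactants: 6 but-3-yn-1-ol
Product: 7 but-3-ynal
Conditions: Dess–Martin periodinane, NaHCO3, CH2Cl2, 0 °C; used at once as a cold solution
Reagents that add atoms: none
Why: Dess–Martin oxidation of a primary alcohol under buffered, non-basic conditions should give the β,γ-ynal without isomerisation to the allenal.

Step 3
Reactants: 5 (R)-silyl enol ether; 7 but-3-ynal
Product: 10 (4aR,5S,8S,8aS)-5-ethenyl-8-hydroxy-4a-methyl-6-methylideneoctahydronaphthalen-1(2H)-one, via lithium enolate 8 (not isolated), via aldol adduct 9 (not isolated)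
Conditions: MeLi, THF, 0 °C; 7, −78 °C; AcOH; Pd(OAc)2 (5 mol %), PPh3 (10 mol %), toluene, 60 °C
Reagents that add atoms: none
Why: MeLi cleaves the enol ether to the regiodefined C4–C5 lithium enolate 8, whose closed (Zimmerman–Traxler) aldol addition to the ynal forms C5–C6, and after protonation the palladium acetate catalyst cycloisomerises the resulting 1,7-enyne 9 (alkyne–alkene coupling at palladium, β-hydride elimination from C12, C–H formation at C17) to form C8–C9. The closest known reaction types are the aldol addition of a conjugate-addition-derived enolate and the palladium-catalysed Alder-ene cycloisomerisation of 1,6- and 1,7-enynes to 1,4-dienes. Ring B closes in a 6-exo-trig mode onto C9, which turns the alkyne into the exocyclic C8=C17 methylene and the propenyl group into the C11=C12 vinyl group. C6 is controlled by the chair aldol transition state of the ring-fixed (E)-enolate (anti adduct) reacting on the face opposite the pseudoaxial propenyl group at C10; C5, α to the ketone, follows from the same event and can equilibrate under the AcOH conditions to the trans-fused isomer; C9 is controlled by the chair-like cyclisation that places C11 equatorial. The step needs regiocontrol of enolisation (secured by the enol ether from step 1), carbonyl addition faster than proton transfer from the acidic ynal (−78 °C, lithium counter-ion) and β-hydride elimination towards C12 and not C9 (the C9–H bond cannot align inside the forming metallacycle).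

Step 4
Reactants: 10 bicyclic ketol
Product: 11 (1S,4S,4aR,8aS)-4-ethenyl-4a-methyl-3,8-dimethylidenedecahydronaphthalen-1-ol
Conditions: Zn, CH2Br2, TiCl4, THF, 0 °C to rt
Reagents that add atoms: dibromomethane, BrCBr
Why: Takai–Lombardo methylenation converts the hindered, enolisable C4 ketone into the exocyclic C4=C19 alkene without base, so the β-hydroxy ketone should neither undergo retro-aldol cleavage nor epimerise at C5, which is fixed from here on.

Step 5
Reactants: 12 ethyl acetoacetate
Product: 13 ethyl (E)-3-{[(trifluoromethyl)sulfonyl]oxy}but-2-enoate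
Conditions: Tf2O, aq. Me4NOH, hexane, 5 °C
Reagents that add atoms: trifluoromethanesulfonic anhydride, O=S(=O)(OS(=O)(=O)C(F)(F)F)C(F)(F)F
Why: O-triflation of the non-chelated ammonium enolate under biphasic conditions should give the (E)-enol triflate, which fixes the later C13=C14 geometry.

Step 6
Reactants: 11 triene alcohol; 13 (E)-enol triflate
Product: 15 ethyl (E)-5-[(1S,4S,4aS,8aR)-4-hydroxy-8a-methyl-2,5-dimethylidenedecahydronaphthalen-1-yl]-3-methylpent-2-enoate, via alkyl(disiamyl)borane 14 (not isolated)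
Conditions: Sia2BH (from BH3·THF and 2-methylbut-2-ene), THF, 0 °C; 13, PdCl2(dppf) (5 mol %), K3PO4, DMF, 50 °C
Reagents that add atoms: none
Why: The hindered dialkylborane should hydroborate the monosubstituted C11=C12 vinyl group in preference to the two 1,1-disubstituted methylenes (boron on C12), and B-alkyl Suzuki–Miyaura coupling with the enol triflate forms C12–C13 with retention of the (E)-geometry.

Step 7
Reactants: 15 enoate
Product: 16 (E)-5-[(1S,4S,4aS,8aR)-4-hydroxy-8a-methyl-2,5-dimethylidenedecahydronaphthalen-1-yl]-3-methylpent-2-en-1-ol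
Conditions: i-Bu2AlH, CH2Cl2, −78 °C
Reagents that add atoms: none
Why: 1,2-Reduction of the α,β-unsaturated ester with i-Bu2AlH gives the allylic alcohol without touching the isolated alkenes.

Step 8
Reactants: 16 allylic alcohol
Product: 17 (E)-5-[(1S,4S,4aS,8aR)-4-hydroxy-8a-methyl-2,5-dimethylidenedecahydronaphthalen-1-yl]-3-methylpent-2-enal
Conditions: MnO2, CH2Cl2, rt
Reagents that add atoms: none
Why: MnO2 oxidises the primary allylic alcohol selectively and leaves the non-allylic secondary C6 hydroxyl untouched.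

Step 9
Reactants: 18 4-methylfuran-2(5H)-one
Product: 19 trimethyl[(4-methylfuran-2-yl)oxy]silane
Conditions: TMSCl, Et3N, CH2Cl2, rt
Reagents that add atoms: chlorotrimethylsilane, C[Si](C)(C)Cl
Why: Soft enolisation of the butenolide at the γ-carbon and O-silylation give the aromatic 2-silyloxyfuran.

Step 10
Reactants: 17 enal; 19 silyloxyfuran
Product: 20 (5S)-5-{(1S,2E)-1-hydroxy-5-[(1S,4S,4aS,8aR)-4-hydroxy-8a-methyl-2,5-dimethylidenedecahydronaphthalen-1-yl]-3-methylpent-2-en-1-yl}-4-methylfuran-2(5H)-one
Conditions: Ti(OiPr)4 (20 mol %), (R)-BINOL (20 mol %, antipode that gives 15S,16S), Et2O, −20 °C; dilute aq. HCl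
Reagents that add atoms: none
Why: Vinylogous Mukaiyama aldol addition of the silyloxyfuran through its γ-carbon to the enal carbonyl (1,2-addition) under a titanium–BINOL Lewis acid should give the threo adduct, the ligand antipode setting C15 and C16 by catalyst control because the decalin stereocentres are remote.

Step 11
Reactants: 20 bis-methylidene diol
Product: 21 (1R,4aR,5S,8S,8aR)-8-hydroxy-5-{(3E,5S)-5-hydroxy-3-methyl-5-[(2S)-3-methyl-5-oxo-2,5-dihydrofuran-2-yl]pent-3-en-1-yl}-1,4a-dimethyl-6-methylidenedecahydronaphthalene-1-carbaldehyde (CNP0113661.1)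
Conditions: Rh(acac)(CO)2 (4 mol %), 2-isopropoxy-1-methyl-3-phenyl-2,3-dihydro-1H-1,3-benzazaphosphole (scaffolding ligand, 20 mol %), p-TsOH (0.2 mol %), CO/H2 (1:1, 400 psi), benzene, 45 °C
Reagents that add atoms: carbon monoxide, [C-]#[O+]
Why: In this directed hydroformylation the ligand exchanges its alkoxy group for the C6 hydroxyl and delivers rhodium hydride to the α-face of the proximal C4=C19 methylene (the C8=C17 methylene is anti to O6 and out of reach), so the formyl group should enter at the more substituted carbon syn to O6 while C19 becomes the β-methyl, which sets C4.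

**Compound list**
1 | 3-methylcyclohex-2-en-1-one | CC1=CC(=O)CCC1 | starting material
2 | propyne | CC#C | starting material
3 | (E)-prop-1-enyl(diisobutyl)alane (formed in the flask) | C/C=C/[Al](CC(C)C)CC(C)C | intermediate
4 | diisobutyl{[(3R)-3-methyl-3-((E)-prop-1-en-1-yl)cyclohex-1-en-1-yl]oxy}alane (formed in the flask) | CC(C)C[Al](CC(C)C)OC1=C[C@](C)(CCC1)/C=C/C | intermediate
5 | (R)-trimethyl{[3-methyl-3-((E)-prop-1-en-1-yl)cyclohex-1-en-1-yl]oxy}silane | C[Si](C)(C)OC1=C[C@](C)(CCC1)/C=C/C | intermediate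
6 | but-3-yn-1-ol | C#CCCO | starting material
7 | but-3-ynal | C#CCC=O | intermediate
8 | lithium (R)-3-methyl-3-[(E)-prop-1-en-1-yl]cyclohex-1-en-1-olate (formed in the flask) | [Li]OC1=C[C@](C)(CCC1)/C=C/C | intermediate
9 | (2S,3R)-2-[(1S)-1-hydroxybut-3-yn-1-yl]-3-methyl-3-[(E)-prop-1-en-1-yl]cyclohexan-1-one (formed in the flask) | C#CC[C@H](O)[C@@H]1[C@](C)(CCCC1=O)/C=C/C | intermediate
10 | (4aR,5S,8S,8aS)-5-ethenyl-8-hydroxy-4a-methyl-6-methylideneoctahydronaphthalen-1(2H)-one (5α-H, 6α-OH, 9β-vinyl, 10β-Me) | C=C1C[C@H](O)[C@@H]2[C@](C)(CCCC2=O)[C@H]1C=C | intermediate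
11 | (1S,4S,4aR,8aS)-4-ethenyl-4a-methyl-3,8-dimethylidenedecahydronaphthalen-1-ol | C=C1C[C@H](O)[C@@H]2[C@](C)(CCCC2=C)[C@H]1C=C | intermediate
12 | ethyl acetoacetate | CCOC(=O)CC(C)=O | starting material
13 | ethyl (E)-3-{[(trifluoromethyl)sulfonyl]oxy}but-2-enoate | C/C(OS(=O)(=O)C(F)(F)F)=C\C(=O)OCC | intermediate
14 | C12-disiamylborane derived from 11 (formed in the flask) | C=C1C[C@H](O)[C@@H]2[C@](C)(CCCC2=C)[C@H]1CCB(C(C)C(C)C)C(C)C(C)C | intermediate
15 | ethyl (E)-5-[(1S,4S,4aS,8aR)-4-hydroxy-8a-methyl-2,5-dimethylidenedecahydronaphthalen-1-yl]-3-methylpent-2-enoate | C=C1C[C@H](O)[C@@H]2[C@](C)(CCCC2=C)[C@H]1CC/C(C)=C/C(=O)OCC | intermediate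
16 | (E)-5-[(1S,4S,4aS,8aR)-4-hydroxy-8a-methyl-2,5-dimethylidenedecahydronaphthalen-1-yl]-3-methylpent-2-en-1-ol | C=C1C[C@H](O)[C@@H]2[C@](C)(CCCC2=C)[C@H]1CC/C(C)=C/CO | intermediate
17 | (E)-5-[(1S,4S,4aS,8aR)-4-hydroxy-8a-methyl-2,5-dimethylidenedecahydronaphthalen-1-yl]-3-methylpent-2-enal | C=C1C[C@H](O)[C@@H]2[C@](C)(CCCC2=C)[C@H]1CC/C(C)=C/C=O | intermediate
18 | 4-methylfuran-2(5H)-one | CC1=CC(=O)OC1 | starting material
19 | trimethyl[(4-methylfuran-2-yl)oxy]silane | Cc1coc(O[Si](C)(C)C)c1 | intermediate
20 | (5S)-5-{(1S,2E)-1-hydroxy-5-[(1S,4S,4aS,8aR)-4-hydroxy-8a-methyl-2,5-dimethylidenedecahydronaphthalen-1-yl]-3-methylpent-2-en-1-yl}-4-methylfuran-2(5H)-one | C=C1C[C@H](O)[C@@H]2[C@](C)(CCCC2=C)[C@H]1CC/C(C)=C/[C@H](O)[C@H]1OC(=O)C=C1C | intermediate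
21 | (1R,4aR,5S,8S,8aR)-8-hydroxy-5-{(3E,5S)-5-hydroxy-3-methyl-5-[(2S)-3-methyl-5-oxo-2,5-dihydrofuran-2-yl]pent-3-en-1-yl}-1,4a-dimethyl-6-methylidenedecahydronaphthalene-1-carbaldehyde | C=C1C[C@H](O)[C@@H]2[C@](C)(CCC[C@@]2(C)C=O)[C@H]1CC/C(C)=C/[C@H](O)[C@H]1OC(=O)C=C1C | target

**Total step count:** 11. **Longest linear sequence:** 8 steps (1, 3, 4, 6, 7, 8, 10, 11).

**Steps most likely to fail**

Step 3. The intermolecular aldol may show poor facial selectivity at C5 (methyl and propenyl on C10 are similar in size); after C5 equilibrates this appears as the C6 epimer of 10. Fallback (from 9, back at 10): the cyclisation of the epimeric aldol gives the 6β-hydroxy ketol F1, whose hydroxyl is anti-periplanar to H5. Mesylation (MsCl, Et3N, CH2Cl2, 0 °C) gives the mesylate F2, which eliminates with DBU to the conjugated enone F3. Copper-catalysed conjugate borylation (B2pin2, CuCl, NaOt-Bu, MeOH, THF) should add boron to C6 from the α-face, away from the axial C10 methyl, and protonate C5 to the trans-decalin, giving the 6α-boryl ketone F4. NaBO3 oxidation with retention returns 10, so C6 is then set by substrate control and not by the aldol.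

Step 11. At the last step the rhodium hydride may be diverted by the free allylic C15 hydroxyl and the butenolide (alcohol isomerisation, conjugate reduction) before it is delivered to the hindered C4. Fallback (from 15, back at 21): the carbonylation is moved to the enoate stage, where only the C6 hydroxyl is present. The same directed hydroformylation of 15 gives the hydroxy aldehyde F5, which is masked as the dimethyl acetal F6 (HC(OMe)3, PPTS, MeOH). i-Bu2AlH then gives the allylic alcohol F7, MnO2 the enal F8, and the vinylogous aldol addition of 19 the adduct F9; PPTS in wet acetone unmasks 21.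

Step 6. The hydroboration may be incompletely site-selective among three alkenes, or the hindered trialkylborane may transmetallate slowly. Fallback (from 11, back at 15): cross metathesis of the vinyl group with methyl vinyl ketone (second-generation Hoveyda–Grubbs catalyst, CH2Cl2, 40 °C; the 1,1-disubstituted methylenes should not take part) gives the enone F10. Conjugate reduction with [(Ph3P)CuH]6 gives the methyl ketone F11, and Horner–Wadsworth–Emmons olefination (triethyl phosphonoacetate, NaH, THF) gives 15 after removal of the minor (Z)-isomer.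

**Further compounds**
F1 | step 3 | (4aR,5S,8R,8aS)-5-ethenyl-8-hydroxy-4a-methyl-6-methylideneoctahydronaphthalen-1(2H)-one (6β-hydroxy epimer of 10) | C=C1C[C@@H](O)[C@@H]2[C@](C)(CCCC2=O)[C@H]1C=C
F2 | step 3 | methanesulfonate of F1 | C=C1C[C@@H](OS(C)(=O)=O)[C@@H]2[C@](C)(CCCC2=O)[C@H]1C=C
F3 | step 3 | (4aR,5S)-5-ethenyl-4a-methyl-6-methylidene-3,4,4a,5,6,7-hexahydronaphthalen-1(2H)-one | C=C1CC=C2[C@](C)(CCCC2=O)[C@H]1C=C
F4 | step 3 | 6α-(pinacolboryl) analogue of 10 (boron in place of the hydroxyl) | C=C1C[C@H](B2OC(C)(C)C(C)(C)O2)[C@@H]2[C@](C)(CCCC2=O)[C@H]1C=C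
F5 | step 11 | ethyl (E)-5-[(1S,4S,4aR,5R,8aR)-5-formyl-4-hydroxy-5,8a-dimethyl-2-methylidenedecahydronaphthalen-1-yl]-3-methylpent-2-enoate | C=C1C[C@H](O)[C@@H]2[C@](C)(CCC[C@@]2(C)C=O)[C@H]1CC/C(C)=C/C(=O)OCC
F6 | step 11 | dimethyl acetal of F5 | C=C1C[C@H](O)[C@@H]2[C@](C)(CCC[C@@]2(C)C(OC)OC)[C@H]1CC/C(C)=C/C(=O)OCC
F7 | step 11 | allylic alcohol from F6 | C=C1C[C@H](O)[C@@H]2[C@](C)(CCC[C@@]2(C)C(OC)OC)[C@H]1CC/C(C)=C/CO
F8 | step 11 | enal from F7 | C=C1C[C@H](O)[C@@H]2[C@](C)(CCC[C@@]2(C)C(OC)OC)[C@H]1CC/C(C)=C/C=O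
F9 | step 11 | C18 dimethyl acetal of 21 | C=C1C[C@H](O)[C@@H]2[C@](C)(CCC[C@@]2(C)C(OC)OC)[C@H]1CC/C(C)=C/[C@H](O)[C@H]1OC(=O)C=C1C
F10 | step 6 | (E)-4-[(1S,4S,4aS,8aR)-4-hydroxy-8a-methyl-2,5-dimethylidenedecahydronaphthalen-1-yl]but-3-en-2-one | C=C1C[C@H](O)[C@@H]2[C@](C)(CCCC2=C)[C@H]1/C=C/C(C)=O
F11 | step 6 | 4-[(1S,4S,4aS,8aR)-4-hydroxy-8a-methyl-2,5-dimethylidenedecahydronaphthalen-1-yl]butan-2-one | C=C1C[C@H](O)[C@@H]2[C@](C)(CCCC2=C)[C@H]1CCC(C)=O
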